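## Retrosynthetic overview

The target is the syn (3R,5S)-diacetate of a 1-aryloctane-3,5-diol. The phenol is unmasked last, by benzyl ether hydrogenolysis, after both carbinols have been acetylated.
C1–C2 is cut between a benzylic Grignard reagent (arene ring plus C1, from vanillin) and a terminal C2–C3 oxirane on a seven-carbon epoxy alcohol (C2–C8).
Structural feature used: O3 on C3 stands 1,3 to the O5 carbinol on C5 across the C4 methylene, and C2 is an unsubstituted CH2. A tert-butyl carbonate on O5 can therefore hand O3 to the inner carbon of a terminal C2=C3 alkene, while iodine lands on C2 and makes it the electrophile for C1.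
Ring order: the benzene ring is bought. The six-membered 1,3-dioxan-2-one (O5, C=O, O3, C3, C4, C5) is closed first, is then traded for the oxirane (O3, C3, C2), and that ring is opened in the fragment union.
C5 is bought as (S)-1,2-epoxypentane, which vinylmagnesium bromide extends to the homoallylic alcohol.

Key step: step 3

Assumption: (S)-1,2-epoxypentane is purchased as the single enantiomer. Chain atoms are numbered C1 (benzylic) to C8 as in the 1-aryloctane name of the target, and O3 and O5 are the oxygens on C3 and C5.

## Route

Step 1
Reactants: 1 (S)-1,2-epoxypentane; 2 vinylmagnesium bromide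
Product: 3 (S)-hept-1-en-4-ol
Conditions: 2 (1.5 equiv), CuI (10 mol %), THF, −30 → 0 °C; aq. NH4Cl
Reagents that add atoms: vinylmagnesium bromide (2), C=C[Mg]Br
Why: Copper-catalysed Grignard opening of a terminal epoxide proceeds by SN2 attack at the unsubstituted CH2, so the C–O bond at the stereocentre (future C5) is untouched and the descriptor stays S because the allyl arm takes the rank of the former oxirane CH2.

Step 2
Reactants: 3 (S)-hept-1-en-4-ol; 4 di-tert-butyl dicarbonate
Product: 5 tert-butyl (S)-hept-1-en-4-yl carbonate
Conditions: 4 (1.8 equiv), DMAP (0.2 equiv), MeCN, rt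
Reagents that add atoms: di-tert-butyl dicarbonate (4), CC(C)(C)OC(=O)OC(=O)OC(C)(C)C
Why: DMAP-catalysed O-tert-butoxycarbonylation of a secondary alcohol is driven by loss of CO2 and tert-butanol and does not involve the stereocentre.

Step 3
Reactants: 5 tert-butyl (S)-hept-1-en-4-yl carbonate
Product: 8 (4S,6S)-4-(iodomethyl)-6-propyl-1,3-dioxan-2-one, via iodonium bromide 6 (not isolated), via tert-butoxydioxanylium bromide 7 (not isolated)
Conditions: IBr (1.3 equiv, added slowly), PhMe, −80 °C; aq. Na2S2O3/NaHCO3
Reagents that add atoms: iodine monobromide, IBr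
Why: Electrophilic iodine from IBr engages the C2=C3 double bond of 5 reversibly as iodonium bromide 6; backside attack of the Boc carbonyl oxygen on C3, the carbon better able to carry positive charge, makes the C3–O bond and leaves iodine on C2, and the cation 7 so formed is dealkylated by bromide to neutral 8. The closest known reaction type is the iodocarbonate cyclisation of homoallylic tert-butyl carbonates, an electrophilic halocyclisation for which IBr at low temperature is an established reagent. The one new ring, the 1,3-dioxan-2-one built from O5, the carbonyl carbon, O3, C3, C4 and C5, closes in the 6-exo mode with the C2–I bond outside the ring, whereas a 7-endo closure would need attack at the less electrophilic unsubstituted C2. C5 (ring C6) dictates the configuration of the new centre C3 (ring C4): the forming ring adopts a chair with the propyl chain equatorial, and the alkene face that also places the nascent CH2I arm equatorial reacts faster, so the 4,6-cis ring with (4S,6S) descriptors, the syn O3/O5 array, should result. The step needs kinetic 1,3-syn diastereoselectivity, which is secured by the reversibility of iodonium formation (both faces stay available and the lower chair is taken), by the low temperature and non-polar solvent that the reactive IBr allows, and by the irreversible loss of the tert-butyl group, which prevents re-opening. Chemoselectivity is not at stake because 5 holds only one alkene and one internal nucleophile.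

Step 4
Reactants: 8 (4S,6S)-4-(iodomethyl)-6-propyl-1,3-dioxan-2-one
Product: 10 (2S)-1-[(2S)-oxiran-2-yl]pentan-2-ol, via iodohydrin diol 9 (not isolated)
Conditions: K2CO3 (3 equiv), MeOH, 0 °C → rt
Reagents that add atoms: none
Why: Base-mediated transesterification of the cyclic carbonate with methanol frees iodohydrin 9, whose O3 alkoxide displaces the neighbouring primary iodide in an intramolecular Williamson reaction (3-exo-tet), and since both C–O bonds at C3 and C5 stay intact the syn relationship is kept.

Step 5
Reactants: 11 vanillin
Product: 12 4-(benzyloxy)-3-methoxybenzaldehyde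
Conditions: BnBr (1.1 equiv), K2CO3, DMF, rt
Reagents that add atoms: benzyl bromide, BrCc1ccccc1
Why: Williamson ether synthesis on the acidic phenol masks the only proton source of the arene fragment with a group that is removable by hydrogenolysis at the end.

Step 6
Reactants: 12 4-(benzyloxy)-3-methoxybenzaldehyde
Product: 13 [4-(benzyloxy)-3-methoxyphenyl]methanol
Conditions: NaBH4, MeOH, 0 °C
Reagents that add atoms: none
Why: Borohydride reduction of an aromatic aldehyde to the benzylic alcohol leaves both aryl ethers untouched.

Step 7
Reactants: 13 [4-(benzyloxy)-3-methoxyphenyl]methanol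
Product: 14 1-(benzyloxy)-4-(chloromethyl)-2-methoxybenzene
Conditions: SOCl2 (1.2 equiv), CH2Cl2, 0 °C
Reagents that add atoms: thionyl chloride, O=S(Cl)Cl
Why: Chlorodehydroxylation through the chlorosulfite is fast at this electron-rich benzylic position, gives only gaseous by-products, and lets the chloride be used promptly without chromatography.

Step 8
Reactants: 14 1-(benzyloxy)-4-(chloromethyl)-2-methoxybenzene
Product: 15 [4-(benzyloxy)-3-methoxybenzyl]magnesium chloride, kept as a titrated solution
Conditions: Mg turnings (3 equiv, I2-activated), 2-MeTHF, slow addition of dilute 14, 0–10 °C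
Reagents that add atoms: magnesium, [Mg]
Why: Grignard formation by insertion of magnesium into the benzylic C–Cl bond is run with excess metal, high dilution, slow addition and 2-MeTHF as solvent, so that free halide stays scarce and Wurtz coupling is held back.

Step 9
Reactants: 10 (2S)-1-[(2S)-oxiran-2-yl]pentan-2-ol; 15 [4-(benzyloxy)-3-methoxybenzyl]magnesium chloride
Product: 16 (3R,5S)-1-[4-(benzyloxy)-3-methoxyphenyl]octane-3,5-diol
Conditions: 15 (3 equiv), CuI (15 mol %), THF/2-MeTHF, −40 → −10 °C; aq. NH4Cl
Reagents that add atoms: none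
Why: In this copper-catalysed Grignard opening of a terminal epoxide one equivalent of 15 is spent on the O5 proton and a second attacks the unhindered C2 in SN2 fashion to form C1–C2, and because no bond at C3 or C5 is broken the syn array is carried over (the C3 descriptor turns from S to R only because C2 loses its heteroatom rank).

Step 10
Reactants: 16 (3R,5S)-1-[4-(benzyloxy)-3-methoxyphenyl]octane-3,5-diol
Product: 17 (3R,5S)-1-[4-(benzyloxy)-3-methoxyphenyl]octane-3,5-diyl diacetate
Conditions: Ac2O (4 equiv), pyridine, DMAP (cat.), CH2Cl2, rt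
Reagents that add atoms: acetic anhydride, CC(=O)OC(C)=O
Why: DMAP-catalysed acylation esterifies both secondary alcohols with retention, while the benzyl ether keeps the phenol from being acetylated.

Step 11
Reactants: 17 (3R,5S)-1-[4-(benzyloxy)-3-methoxyphenyl]octane-3,5-diyl diacetate
Product: 18 (3R,5S)-1-(4-hydroxy-3-methoxyphenyl)octane-3,5-diyl diacetate (target)
Conditions: H2 (1 atm), Pd/C (10 wt %), EtOAc, rt
Reagents that add atoms: none
Why: Catalytic hydrogenolysis cleaves only the benzylic C–O bond of the aryl benzyl ether, since the two acetates sit on non-benzylic, non-allylic secondary carbons and the aprotic solvent excludes transesterification.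

## Compound list

1 | (S)-1,2-epoxypentane | CCC[C@H]1CO1 | starting material
2 | vinylmagnesium bromide | C=C[Mg]Br | starting material
3 | (S)-hept-1-en-4-ol | CCC[C@H](O)CC=C | intermediate
4 | di-tert-butyl dicarbonate | CC(C)(C)OC(=O)OC(=O)OC(C)(C)C | starting material
5 | tert-butyl (S)-hept-1-en-4-yl carbonate | CCC[C@@H](CC=C)OC(=O)OC(C)(C)C | intermediate
6 | (2R)-2-{(2S)-2-[(tert-butoxycarbonyl)oxy]pentyl}iodiran-1-ium bromide (productive iodonium ion, iodine anti to the incoming oxygen) | CCC[C@@H](C[C@@H]1C[I+]1)OC(=O)OC(C)(C)C.[Br-] | intermediate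
7 | (4S,6S)-2-tert-butoxy-4-(iodomethyl)-6-propyl-1,3-dioxan-2-ylium bromide | CCC[C@H]1C[C@@H](CI)O[C+](OC(C)(C)C)O1.[Br-] | intermediate
8 | (4S,6S)-4-(iodomethyl)-6-propyl-1,3-dioxan-2-one (4,6-cis) | CCC[C@H]1C[C@@H](CI)OC(=O)O1 | intermediate
9 | (2S,4S)-1-iodoheptane-2,4-diol | CCC[C@H](O)C[C@H](O)CI | intermediate
10 | (2S)-1-[(2S)-oxiran-2-yl]pentan-2-ol (syn epoxy alcohol) | CCC[C@H](O)C[C@H]1CO1 | intermediate
11 | vanillin | COc1cc(C=O)ccc1O | starting material
12 | 4-(benzyloxy)-3-methoxybenzaldehyde | COc1cc(C=O)ccc1OCc1ccccc1 | intermediate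
13 | [4-(benzyloxy)-3-methoxyphenyl]methanol | COc1cc(CO)ccc1OCc1ccccc1 | intermediate
14 | 1-(benzyloxy)-4-(chloromethyl)-2-methoxybenzene | COc1cc(CCl)ccc1OCc1ccccc1 | intermediate
15 | [4-(benzyloxy)-3-methoxybenzyl]magnesium chloride | COc1cc(C[Mg]Cl)ccc1OCc1ccccc1 | intermediate
16 | (3R,5S)-1-[4-(benzyloxy)-3-methoxyphenyl]octane-3,5-diol | CCC[C@H](O)C[C@H](O)CCc1ccc(OCc2ccccc2)c(OC)c1 | intermediate
17 | (3R,5S)-1-[4-(benzyloxy)-3-methoxyphenyl]octane-3,5-diyl diacetate | CCC[C@@H](C[C@@H](CCc1ccc(OCc2ccccc2)c(OC)c1)OC(C)=O)OC(C)=O | intermediate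
18 | (3R,5S)-1-(4-hydroxy-3-methoxyphenyl)octane-3,5-diyl diacetate | CCC[C@@H](C[C@@H](CCc1ccc(O)c(OC)c1)OC(C)=O)OC(C)=O | target

## Step count and risks

Total step count: 11.
Longest linear sequence: 7 steps (1, 2, 3, 4, 9, 10, 11). The vanillin branch (5, 6, 7, 8, 9, 10, 11) is equally long.

**Step 3**
- What may go wrong: erosion of facial selectivity in the ring closure, or plain addition of IBr across the alkene outrunning cyclisation.
- The fallback replaces 1,3-induction by catalyst control. It sets out from 3 and comes back at 10.
- 3 is silylated (TBSCl, imidazole, DMF) to tert-butyl{[(4S)-hept-1-en-4-yl]oxy}dimethylsilane F1.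
- F1 is epoxidised without selectivity (mCPBA, CH2Cl2) to the epimeric oxiranes tert-butyldimethyl{[(2S)-1-(oxiran-2-yl)pentan-2-yl]oxy}silane F2.
- F2 is submitted to hydrolytic kinetic resolution with water (0.55 equiv) and (S,S)-(salen)Co(OAc). This is the trivalent cobalt acetate complex of N,N'-bis(3,5-di-tert-butylsalicylidene)cyclohexane-1,2-diamine.
- That catalyst enantiomer should hydrolyse the (R)-oxirane epimer and leave the syn epoxide tert-butyldimethyl({(2S)-1-[(2S)-oxiran-2-yl]pentan-2-yl}oxy)silane F3.
- F3 is separated from the polar diol and desilylated with Bu4NF in THF to 10.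

**Step 8**
- What may go wrong: Wurtz-type homocoupling of the electron-rich benzylic chloride at the metal surface, and decay of the chloride before insertion.
- The fallback uses a sulfone-stabilised benzylic carbanion in place of the organomagnesium reagent. It sets out from 14 and comes back at 16.
- 14 is treated with PhSO2Na in DMF to give 1-(benzyloxy)-2-methoxy-4-[(phenylsulfonyl)methyl]benzene F4.
- F4 is lithiated with n-BuLi (THF, −78 °C). About 2.2 equiv of the anion are used, so that one equivalent takes up the O5 proton.
- Warming the anion with 10 in the presence of DMPU should open the oxirane at C2. The product is (3S,5S)-1-[4-(benzyloxy)-3-methoxyphenyl]-1-(phenylsulfonyl)octane-3,5-diol F5, as epimers at C1. Its C3 descriptor changes only through the rank of sulfur.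
- Reductive desulfonylation with Mg in MeOH removes the sulfonyl group together with the C1 stereocentre and gives 16.

**Step 9**
- What may go wrong: opening of the oxirane by chloride from the magnesium salts, thermal decay of the benzylic copper species by homocoupling, and sluggish reaction of the alkoxide-bearing epoxide.
- The fallback uses aldehyde umpolung with a halide-free lithium nucleophile. It sets out from 12 (with 10 as partner) and comes back at 17.
- 12 is condensed with propane-1,3-dithiol (BF3·OEt2, CH2Cl2) to 2-[4-(benzyloxy)-3-methoxyphenyl]-1,3-dithiane F6.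
- F6 is lithiated (n-BuLi, THF, −78 → −20 °C, about 2.2 equiv of anion) and opens 10 at C2. This gives (2S,4S)-1-{2-[4-(benzyloxy)-3-methoxyphenyl]-1,3-dithian-2-yl}heptane-2,4-diol F7.
- Acetylation (Ac2O, pyridine, DMAP) gives (2S,4S)-1-{2-[4-(benzyloxy)-3-methoxyphenyl]-1,3-dithian-2-yl}heptane-2,4-diyl diacetate F8.
- Raney nickel in EtOH reduces the dithioacetal carbon to the C1 methylene and gives 17. Any loss of the benzyl group at that point only anticipates step 11.

## Further compounds

F1 | step 3 | tert-butyl{[(4S)-hept-1-en-4-yl]oxy}dimethylsilane | CCC[C@@H](CC=C)O[Si](C)(C)C(C)(C)C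
F2 | step 3 | tert-butyldimethyl{[(2S)-1-(oxiran-2-yl)pentan-2-yl]oxy}silane, both epimers at the oxirane carbon | CCC[C@@H](CC1CO1)O[Si](C)(C)C(C)(C)C
F3 | step 3 | tert-butyldimethyl({(2S)-1-[(2S)-oxiran-2-yl]pentan-2-yl}oxy)silane | CCC[C@@H](C[C@H]1CO1)O[Si](C)(C)C(C)(C)C
F4 | step 8 | 1-(benzyloxy)-2-methoxy-4-[(phenylsulfonyl)methyl]benzene | COc1cc(CS(=O)(=O)c2ccccc2)ccc1OCc1ccccc1
F5 | step 8 | (3S,5S)-1-[4-(benzyloxy)-3-methoxyphenyl]-1-(phenylsulfonyl)octane-3,5-diol, both epimers at C1 | CCC[C@H](O)C[C@H](O)CC(c1ccc(OCc2ccccc2)c(OC)c1)S(=O)(=O)c1ccccc1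
F6 | step 9 | 2-[4-(benzyloxy)-3-methoxyphenyl]-1,3-dithiane | COc1cc(C2SCCCS2)ccc1OCc1ccccc1
F7 | step 9 | (2S,4S)-1-{2-[4-(benzyloxy)-3-methoxyphenyl]-1,3-dithian-2-yl}heptane-2,4-diol | CCC[C@H](O)C[C@H](O)CC1(SCCCS1)c1ccc(OCc2ccccc2)c(OC)c1
F8 | step 9 | (2S,4S)-1-{2-[4-(benzyloxy)-3-methoxyphenyl]-1,3-dithian-2-yl}heptane-2,4-diyl diacetate | CCC[C@@H](C[C@@H](CC1(SCCCS1)c1ccc(OCc2ccccc2)c(OC)c1)OC(C)=O)OC(C)=O
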